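**Plan**

Oxolane numbering used throughout: O1, C2 (bears C1′, the ester carbinol), C3, C4, C5 (bears the hydroxymethine–pyranone arm).
1. Retrosynthetic cuts, in order: the silyl groups; pyranone C3=C4 (ring-closing metathesis) and the acrylate C–O; the allyl C–C bond at pyranone C6; the caffeate C–O; CH3–C1′; then C1′–C2 by a [2,3]-Wittig–Still shift; the glycal is cut back to D-gulono-1,4-lactone.
2. Feature that allows the key event: C2 lies between ring O1 and C3, and C1′ carries an oxygen. C2 can therefore be the enol-ether terminus O1–C2=C3 of a 2,3-dihydrofuran whose allylic C4 holds an oxygen cis to the C5 arm. A CH2 carbanion tethered to that oxygen must bond to C2 on that face; the tether oxygen becomes the C1′ oxygen, C4–O is lost, and the C3=C4 alkene left behind is hydrogenated.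
3. Forward order: the oxolane ring is the lactone ring of the sugar and is never opened (lactone → lactol → glycal → 2,5-dihydrofuran → oxolane). Then come the C1′ methyl, the caffeate, the C5 arm, and last the pyranone ring by metathesis.
4. Stereochemistry: C5 and the free carbinol are C-4 and C-5 of the gulonolactone, and its C-3 oxygen is the temporary C4–O. C2 follows from it by suprafacial 1,3-transfer, C1′ from chelation-controlled methyl addition, and pyranone C6 from reagent-controlled allylboration matched with the Felkin–Anh preference.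

Key step: step 5

Assumption: D-gulono-1,4-lactone, caffeic acid, tributyl(iodomethyl)stannane and a preformed solution of B-allyldiisopinocampheylborane of the (−)-α-pinene series are taken as purchasable; the catechol is carried as its bis-silyl ether so that one fluoride treatment ends the route.

**Route**

Step 1
Reactants: 1 D-gulono-1,4-lactone
Product: 2 2,3:5,6-di-O-isopropylidene-D-gulono-1,4-lactone
Conditions: 2,2-dimethoxypropane, TsOH (cat.), acetone, rt
Reagents that add atoms: 2,2-dimethoxypropane, COC(C)(C)OC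
Why: Acid-catalysed transacetalisation (acetonide formation): the cis-2,3-diol of the lactone ring and the terminal 5,6-diol should each close a five-membered isopropylidene acetal, and no stereocenter is touched.

Step 2
Reactants: 2 2,3:5,6-di-O-isopropylidene-D-gulono-1,4-lactone
Product: 3 2,3:5,6-di-O-isopropylidene-D-gulofuranose (lactol, anomer mixture)
Conditions: DIBAL-H, CH2Cl2, −78 °C; Rochelle salt work-up
Reagents that add atoms: none
Why: DIBAL-H half-reduction of a γ-lactone: the tetrahedral aluminium hemiacetal is stable at −78 °C and should give the lactol on work-up.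

Step 3
Reactants: 3 2,3:5,6-di-O-isopropylidene-D-gulofuranose
Product: 5 (2R,3S)-2-[(4R)-2,2-dimethyl-1,3-dioxolan-4-yl]-2,3-dihydrofuran-3-ol, via furanosyl chloride 4 (not isolated)
Conditions: CCl4, P(NMe2)3, THF, −78 °C → rt; then Li, NH3(l), THF, −78 °C; NH4Cl
Reagents that add atoms: none
Why: Appel-type chlorination of the anomeric hydroxyl followed by dissolving-metal reduction: the anomeric carbanion expels O-2 of the 2,3-acetonide (reductive β-elimination, a known way to furanoid glycals), which loses acetone, frees the 3-hydroxyl and leaves C-3, C-4 and C-5 untouched.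

Step 4
Reactants: 5 (2R,3S)-2-[(4R)-2,2-dimethyl-1,3-dioxolan-4-yl]-2,3-dihydrofuran-3-ol
Product: 6 tributyl[({(2R,3S)-2-[(4R)-2,2-dimethyl-1,3-dioxolan-4-yl]-2,3-dihydrofuran-3-yl}oxy)methyl]stannane
Conditions: KH, THF, 0 °C; then Bu3SnCH2I, 18-crown-6 (cat.), rt
Reagents that add atoms: tributyl(iodomethyl)stannane, CCCC[Sn](CI)(CCCC)CCCC
Why: Williamson etherification: the potassium alkoxide displaces iodide from the primary α-stannyl iodide, the usual way to set up a Wittig–Still substrate, and the basic conditions spare the acid-labile glycal.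

Step 5
Reactants: 6 tributyl[({(2R,3S)-2-[(4R)-2,2-dimethyl-1,3-dioxolan-4-yl]-2,3-dihydrofuran-3-yl}oxy)methyl]stannane
Product: 8 [(2S,5R)-5-[(4R)-2,2-dimethyl-1,3-dioxolan-4-yl]-2,5-dihydrofuran-2-yl]methanol, via lithiomethyl ether 7 (not isolated)
Conditions: n-BuLi, THF, −78 °C; NH4Cl
Reagents that add atoms: none
Why: Proposed new method: tin–lithium exchange at −78 °C gives the non-stabilised α-alkoxymethyllithium 7, which should undergo a concerted [2,3]-Wittig (Wittig–Still) shift through a five-membered envelope transition state over O–C4–C3=C2 of the glycal, making the C2–CH2 bond, breaking C4–O and moving the double bond to C3=C4. The closest known reaction types are the Wittig–Still rearrangement of stannylmethyl ethers of cyclic allylic alcohols and the Ireland–Claisen rearrangement of furanoid glycal esters, which turns the same C4–O stereocenter into a C2–C bond. No ring is closed: the five-membered oxygen ring of the sugar is kept throughout. The only new stereocenter, C2, is set by the C4–O stereocenter (C-3 of the gulonolactone), because the tethered carbanion can reach C2 only on the face that carries this oxygen, which is also the face of the C5 arm, so the 2,5-cis ring should result. The step needs the [2,3] shift to win over the [1,2] shift and over lithiation of the enol-ether C2–H; the low temperature, the fast exchange at tin and the fact that C2 is the electrophilic end of the enol ether (as in Ferrier-type SN2′ substitutions) should secure this.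

Step 6
Reactants: 8 [(2S,5R)-5-[(4R)-2,2-dimethyl-1,3-dioxolan-4-yl]-2,5-dihydrofuran-2-yl]methanol
Product: 9 [(2S,5R)-5-[(4R)-2,2-dimethyl-1,3-dioxolan-4-yl]oxolan-2-yl]methanol
Conditions: H2 (1 atm), 5% Rh/Al2O3, EtOAc, rt
Reagents that add atoms: none
Why: Heterogeneous hydrogenation of the ring alkene; rhodium on alumina is chosen to avoid hydrogenolysis of the two allylic C–O bonds, and no stereocenter changes.

Step 7
Reactants: 9 [(2S,5R)-5-[(4R)-2,2-dimethyl-1,3-dioxolan-4-yl]oxolan-2-yl]methanol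
Product: 10 (2S,5R)-5-[(4R)-2,2-dimethyl-1,3-dioxolan-4-yl]oxolane-2-carbaldehyde
Conditions: Dess–Martin periodinane, CH2Cl2, 0 °C → rt
Reagents that add atoms: none
Why: Dess–Martin oxidation of the primary alcohol under nearly neutral conditions, which should not epimerise the α-alkoxy aldehyde.

Step 8
Reactants: 10 (2S,5R)-5-[(4R)-2,2-dimethyl-1,3-dioxolan-4-yl]oxolane-2-carbaldehyde
Product: 11 (1S)-1-{(2S,5R)-5-[(4R)-2,2-dimethyl-1,3-dioxolan-4-yl]oxolan-2-yl}ethan-1-ol
Conditions: MeMgBr, MgBr2·OEt2, CH2Cl2, −78 °C; NH4Cl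
Reagents that add atoms: methylmagnesium bromide, C[Mg]Br
Why: Chelation-controlled (Cram-chelate) Grignard addition: magnesium bridges the aldehyde oxygen and ring O1, methyl adds from the side of the C2 hydrogen and should set the (S) carbinol, threo to O1.

Step 9
Reactants: 12 caffeic acid
Product: 14 (2E)-3-[3,4-bis(tert-butyldimethylsilyloxy)phenyl]prop-2-enoic acid, via tris-silyl derivative 13 (not isolated)
Conditions: TBSCl, imidazole, DMF, rt; then AcOH/THF/H2O, rt
Reagents that add atoms: tert-butyldimethylsilyl chloride, CC(C)(C)[Si](C)(C)Cl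
Why: Exhaustive silylation followed by selective acidic hydrolysis of the labile silyl ester, which should leave the two aryl silyl ethers in place.

Step 10
Reactants: 11 (1S)-1-{(2S,5R)-5-[(4R)-2,2-dimethyl-1,3-dioxolan-4-yl]oxolan-2-yl}ethan-1-ol; 14 (2E)-3-[3,4-bis(tert-butyldimethylsilyloxy)phenyl]prop-2-enoic acid
Product: 15 (1S)-1-{(2S,5R)-5-[(4R)-2,2-dimethyl-1,3-dioxolan-4-yl]oxolan-2-yl}ethyl (2E)-3-[3,4-bis(tert-butyldimethylsilyloxy)phenyl]prop-2-enoate
Conditions: DCC, DMAP (cat.), CH2Cl2, rt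
Reagents that add atoms: none
Why: Steglich esterification; the carbinol C–O bond is not broken, so the C1′ configuration is retained.

Step 11
Reactants: 15 the acetonide ester
Product: 16 (1S)-1-{(2S,5R)-5-[(1R)-1,2-dihydroxyethyl]oxolan-2-yl}ethyl (2E)-3-[3,4-bis(tert-butyldimethylsilyloxy)phenyl]prop-2-enoate
Conditions: AcOH/H2O (4:1), 40 °C
Reagents that add atoms: none
Why: Acid hydrolysis of the terminal isopropylidene acetal; aryl silyl ethers and the ester should be stable to aqueous acetic acid.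

Step 12
Reactants: 16 the diol
Product: 17 (1S)-1-{(2S,5R)-5-[(1R)-1,2-bis(triethylsilyloxy)ethyl]oxolan-2-yl}ethyl (2E)-3-[3,4-bis(tert-butyldimethylsilyloxy)phenyl]prop-2-enoate
Conditions: TESOTf, 2,6-lutidine, CH2Cl2, −78 °C
Reagents that add atoms: triethylsilyl trifluoromethanesulfonate, CC[Si](CC)(CC)OS(=O)(=O)C(F)(F)F
Why: Silylation of both hydroxyls with the silyl triflate and a hindered base.

Step 13
Reactants: 17 the bis(triethylsilyl) ether
Product: 18 (1S)-1-{(2S,5R)-5-[(1S)-2-oxo-1-(triethylsilyloxy)ethyl]oxolan-2-yl}ethyl (2E)-3-[3,4-bis(tert-butyldimethylsilyloxy)phenyl]prop-2-enoate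
Conditions: (COCl)2, DMSO, CH2Cl2, −78 → −30 °C; then Et3N, −78 °C → rt
Reagents that add atoms: none
Why: Swern oxidation applied directly to the bis-silyl ether: the primary triethylsilyl ether is cleaved and oxidised in the chlorosulfonium medium much faster than the secondary one (a known selective oxidation of primary TES ethers), which should give the α-silyloxy aldehyde.

Step 14
Reactants: 18 the α-silyloxy aldehyde
Product: 19 (1S)-1-{(2S,5R)-5-[(1R,2R)-2-hydroxy-1-(triethylsilyloxy)pent-4-en-1-yl]oxolan-2-yl}ethyl (2E)-3-[3,4-bis(tert-butyldimethylsilyloxy)phenyl]prop-2-enoate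
Conditions: lIpc2B(allyl) [(−)-α-pinene series], Et2O, −78 °C; then pH 7 buffer, MeOH, 30% H2O2, 0 °C
Reagents that add atoms: B-allyldiisopinocampheylborane of the (−)-α-pinene series, C=CCB([C@H]1C[C@H]2C[C@@H]([C@@H]1C)C2(C)C)[C@H]1C[C@H]2C[C@@H]([C@@H]1C)C2(C)C
Why: Brown allylation: the allyl group is delivered through a chair six-membered transition state to the Re face, and the Felkin–Anh preference of the α-silyloxy aldehyde (anti product) is for the same face, so the matched pair should set the (R) homoallylic carbinol.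

Step 15
Reactants: 19 the homoallylic alcohol
Product: 20 (1S)-1-{(2S,5R)-5-[(1S,2R)-2-(prop-2-enoyloxy)-1-(triethylsilyloxy)pent-4-en-1-yl]oxolan-2-yl}ethyl (2E)-3-[3,4-bis(tert-butyldimethylsilyloxy)phenyl]prop-2-enoate
Conditions: acryloyl chloride, Et3N, DMAP (cat.), CH2Cl2, 0 °C
Reagents that add atoms: acryloyl chloride, C=CC(=O)Cl
Why: Acylation of the secondary alcohol with the acid chloride.

Step 16
Reactants: 20 the acrylate
Product: 21 (1S)-1-{(2S,5R)-5-[(S)-[(2R)-6-oxo-3,6-dihydro-2H-pyran-2-yl](triethylsilyloxy)methyl]oxolan-2-yl}ethyl (2E)-3-[3,4-bis(tert-butyldimethylsilyloxy)phenyl]prop-2-enoate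
Conditions: Grubbs second-generation catalyst (5 mol %), CH2Cl2 (high dilution), 40 °C
Reagents that add atoms: none
Why: Ring-closing metathesis: the acrylate and the terminal alkene should close the six-membered unsaturated lactone with loss of ethene, while the 1,2-disubstituted, electron-poor cinnamate alkene should react much more slowly.

Step 17
Reactants: 21 the silyl-protected lactone
Product: 22 (1S)-1-{(2S,5R)-5-[(S)-hydroxy[(2R)-6-oxo-3,6-dihydro-2H-pyran-2-yl]methyl]oxolan-2-yl}ethyl (2E)-3-(3,4-dihydroxyphenyl)prop-2-enoate (target)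
Conditions: HF·pyridine, pyridine, THF, 0 °C → rt
Reagents that add atoms: none
Why: Fluoride-mediated desilylation should remove the two aryl silyl ethers and the secondary TES ether under buffered conditions that the enoate lactone and the caffeate ester tolerate.

**Compound list**

1 | D-gulono-1,4-lactone | O=C1[C@H](O)[C@H](O)[C@H]([C@H](O)CO)O1 | starting material
2 | 2,3:5,6-di-O-isopropylidene-D-gulono-1,4-lactone | O=C1[C@@H]2OC(C)(C)O[C@@H]2[C@H]([C@H]3COC(C)(C)O3)O1 | intermediate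
3 | 2,3:5,6-di-O-isopropylidene-D-gulofuranose (anomer mixture) | OC1[C@@H]2OC(C)(C)O[C@@H]2[C@H]([C@H]3COC(C)(C)O3)O1 | intermediate
4 | 2,3:5,6-di-O-isopropylidene-D-gulofuranosyl chloride | ClC1[C@@H]2OC(C)(C)O[C@@H]2[C@H]([C@H]3COC(C)(C)O3)O1 | intermediate (not isolated)
5 | (2R,3S)-2-[(4R)-2,2-dimethyl-1,3-dioxolan-4-yl]-2,3-dihydrofuran-3-ol (1,4-anhydro-2-deoxy-5,6-O-isopropylidene-D-xylo-hex-1-enitol) | C1=C[C@H](O)[C@H]([C@H]2COC(C)(C)O2)O1 | intermediate
6 | tributyl[({(2R,3S)-2-[(4R)-2,2-dimethyl-1,3-dioxolan-4-yl]-2,3-dihydrofuran-3-yl}oxy)methyl]stannane | C1=C[C@H](OC[Sn](CCCC)(CCCC)CCCC)[C@H]([C@H]2COC(C)(C)O2)O1 | intermediate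
7 | ({(2R,3S)-2-[(4R)-2,2-dimethyl-1,3-dioxolan-4-yl]-2,3-dihydrofuran-3-yl}oxy)methyllithium | C1=C[C@H](OC[Li])[C@H]([C@H]2COC(C)(C)O2)O1 | intermediate (not isolated)
8 | [(2S,5R)-5-[(4R)-2,2-dimethyl-1,3-dioxolan-4-yl]-2,5-dihydrofuran-2-yl]methanol | OC[C@@H]1C=C[C@H]([C@H]2COC(C)(C)O2)O1 | intermediate
9 | [(2S,5R)-5-[(4R)-2,2-dimethyl-1,3-dioxolan-4-yl]oxolan-2-yl]methanol | OC[C@@H]1CC[C@H]([C@H]2COC(C)(C)O2)O1 | intermediate
10 | (2S,5R)-5-[(4R)-2,2-dimethyl-1,3-dioxolan-4-yl]oxolane-2-carbaldehyde | O=C[C@@H]1CC[C@H]([C@H]2COC(C)(C)O2)O1 | intermediate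
11 | (1S)-1-{(2S,5R)-5-[(4R)-2,2-dimethyl-1,3-dioxolan-4-yl]oxolan-2-yl}ethan-1-ol | C[C@H](O)[C@@H]1CC[C@H]([C@H]2COC(C)(C)O2)O1 | intermediate
12 | caffeic acid, (2E)-3-(3,4-dihydroxyphenyl)prop-2-enoic acid | OC(=O)/C=C/c1ccc(O)c(O)c1 | starting material
13 | tert-butyldimethylsilyl (2E)-3-[3,4-bis(tert-butyldimethylsilyloxy)phenyl]prop-2-enoate | CC(C)(C)[Si](C)(C)OC(=O)/C=C/c1ccc(O[Si](C)(C)C(C)(C)C)c(O[Si](C)(C)C(C)(C)C)c1 | intermediate (not isolated)
14 | (2E)-3-[3,4-bis(tert-butyldimethylsilyloxy)phenyl]prop-2-enoic acid | OC(=O)/C=C/c1ccc(O[Si](C)(C)C(C)(C)C)c(O[Si](C)(C)C(C)(C)C)c1 | intermediate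
15 | (1S)-1-{(2S,5R)-5-[(4R)-2,2-dimethyl-1,3-dioxolan-4-yl]oxolan-2-yl}ethyl (2E)-3-[3,4-bis(tert-butyldimethylsilyloxy)phenyl]prop-2-enoate | C[C@H](OC(=O)/C=C/c1ccc(O[Si](C)(C)C(C)(C)C)c(O[Si](C)(C)C(C)(C)C)c1)[C@@H]1CC[C@H]([C@H]2COC(C)(C)O2)O1 | intermediate
16 | (1S)-1-{(2S,5R)-5-[(1R)-1,2-dihydroxyethyl]oxolan-2-yl}ethyl (2E)-3-[3,4-bis(tert-butyldimethylsilyloxy)phenyl]prop-2-enoate | C[C@H](OC(=O)/C=C/c1ccc(O[Si](C)(C)C(C)(C)C)c(O[Si](C)(C)C(C)(C)C)c1)[C@@H]1CC[C@H]([C@H](O)CO)O1 | intermediate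
17 | (1S)-1-{(2S,5R)-5-[(1R)-1,2-bis(triethylsilyloxy)ethyl]oxolan-2-yl}ethyl (2E)-3-[3,4-bis(tert-butyldimethylsilyloxy)phenyl]prop-2-enoate | C[C@H](OC(=O)/C=C/c1ccc(O[Si](C)(C)C(C)(C)C)c(O[Si](C)(C)C(C)(C)C)c1)[C@@H]1CC[C@H]([C@H](O[Si](CC)(CC)CC)CO[Si](CC)(CC)CC)O1 | intermediate
18 | (1S)-1-{(2S,5R)-5-[(1S)-2-oxo-1-(triethylsilyloxy)ethyl]oxolan-2-yl}ethyl (2E)-3-[3,4-bis(tert-butyldimethylsilyloxy)phenyl]prop-2-enoate | C[C@H](OC(=O)/C=C/c1ccc(O[Si](C)(C)C(C)(C)C)c(O[Si](C)(C)C(C)(C)C)c1)[C@@H]1CC[C@H]([C@H](O[Si](CC)(CC)CC)C=O)O1 | intermediate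
19 | (1S)-1-{(2S,5R)-5-[(1R,2R)-2-hydroxy-1-(triethylsilyloxy)pent-4-en-1-yl]oxolan-2-yl}ethyl (2E)-3-[3,4-bis(tert-butyldimethylsilyloxy)phenyl]prop-2-enoate | C[C@H](OC(=O)/C=C/c1ccc(O[Si](C)(C)C(C)(C)C)c(O[Si](C)(C)C(C)(C)C)c1)[C@@H]1CC[C@H]([C@H](O[Si](CC)(CC)CC)[C@H](O)CC=C)O1 | intermediate
20 | (1S)-1-{(2S,5R)-5-[(1S,2R)-2-(prop-2-enoyloxy)-1-(triethylsilyloxy)pent-4-en-1-yl]oxolan-2-yl}ethyl (2E)-3-[3,4-bis(tert-butyldimethylsilyloxy)phenyl]prop-2-enoate | C[C@H](OC(=O)/C=C/c1ccc(O[Si](C)(C)C(C)(C)C)c(O[Si](C)(C)C(C)(C)C)c1)[C@@H]1CC[C@H]([C@H](O[Si](CC)(CC)CC)[C@H](OC(=O)C=C)CC=C)O1 | intermediate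
21 | (1S)-1-{(2S,5R)-5-[(S)-[(2R)-6-oxo-3,6-dihydro-2H-pyran-2-yl](triethylsilyloxy)methyl]oxolan-2-yl}ethyl (2E)-3-[3,4-bis(tert-butyldimethylsilyloxy)phenyl]prop-2-enoate | C[C@H](OC(=O)/C=C/c1ccc(O[Si](C)(C)C(C)(C)C)c(O[Si](C)(C)C(C)(C)C)c1)[C@@H]1CC[C@H]([C@H](O[Si](CC)(CC)CC)[C@H]2CC=CC(=O)O2)O1 | intermediate
22 | (1S)-1-{(2S,5R)-5-[(S)-hydroxy[(2R)-6-oxo-3,6-dihydro-2H-pyran-2-yl]methyl]oxolan-2-yl}ethyl (2E)-3-(3,4-dihydroxyphenyl)prop-2-enoate | C[C@H](OC(=O)/C=C/c1ccc(O)c(O)c1)[C@@H]1CC[C@H]([C@H](O)[C@H]2CC=CC(=O)O2)O1 | target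

**Step count**

Total steps: 17. Longest linear sequence: 16 steps (steps 1–8 and 10–17, from D-gulono-1,4-lactone); step 9 is the one-step side branch.

**Steps most likely to fail**

1. Step 5 (proposed new method). What may go wrong: the lithiomethyl ether may take the radical [1,2]-shift or be protonated, or n-butyllithium may metalate the enol-ether C–H instead of exchanging at tin. The fallback uses known chemistry, sets out from 5 and comes back at 10. Acylation of glycal alcohol 5 with benzyloxyacetyl chloride and pyridine should give (2R,3S)-2-[(4R)-2,2-dimethyl-1,3-dioxolan-4-yl]-2,3-dihydrofuran-3-yl 2-(benzyloxy)acetate F1. LDA and then Me3SiCl/Et3N in THF at −78 °C should give the silyl ketene acetal F2. On warming to room temperature F2 undergoes the Ireland–Claisen rearrangement, a [3,3] shift across the same O–C4–C3=C2 unit and suprafacial like the key step, to the trimethylsilyl ester F3 and, after aqueous work-up, the acid F4. Hydrogenation over Pd/C saturates the ring alkene and removes the benzyl ether to give the α-hydroxy acid F5. Lead tetraacetate in benzene cleaves F5 to aldehyde 10, where the route is rejoined. The carbon next to the carboxyl group becomes the aldehyde carbon, so its configuration in F3 to F5 is of no concern and is left undefined.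

2. Step 8. What may go wrong: poor facial selectivity if magnesium chelation competes badly with open-chain addition of the small methyl nucleophile. The fallback sets out from 11 (as its epimer mixture at the carbinol carbon) and comes back at 11. Dess–Martin oxidation gives the methyl ketone 1-{(2S,5R)-5-[(4R)-2,2-dimethyl-1,3-dioxolan-4-yl]oxolan-2-yl}ethan-1-one F6, and F6 is reduced with L-Selectride in THF at −78 °C. A bulky non-chelating hydride follows the Felkin–Anh polar model and should give the same threo alcohol 11.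

3. Step 13. What may go wrong: loss of the secondary silyl ether as well, or incomplete cleavage of the primary one, in the chlorosulfonium medium. The fallback sets out from 17 and comes back at 18. Aqueous acetic acid in THF at 0 °C should remove only the primary triethylsilyl ether to give the primary alcohol (1S)-1-{(2S,5R)-5-[(1R)-2-hydroxy-1-(triethylsilyloxy)ethyl]oxolan-2-yl}ethyl (2E)-3-[3,4-bis(tert-butyldimethylsilyloxy)phenyl]prop-2-enoate F7, and a Dess–Martin oxidation of F7 gives aldehyde 18.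

**Further compounds**

F1 | step 5 | (2R,3S)-2-[(4R)-2,2-dimethyl-1,3-dioxolan-4-yl]-2,3-dihydrofuran-3-yl 2-(benzyloxy)acetate | C1=C[C@H](OC(=O)COCc3ccccc3)[C@H]([C@H]2COC(C)(C)O2)O1
F2 | step 5 | trimethylsilyl ketene acetal of F1, [2-(benzyloxy)-1-({(2R,3S)-2-[(4R)-2,2-dimethyl-1,3-dioxolan-4-yl]-2,3-dihydrofuran-3-yl}oxy)ethenyl]oxy(trimethyl)silane | C1=C[C@H](OC(O[Si](C)(C)C)=COCc3ccccc3)[C@H]([C@H]2COC(C)(C)O2)O1
F3 | step 5 | trimethylsilyl 2-(benzyloxy)-2-[(2S,5R)-5-[(4R)-2,2-dimethyl-1,3-dioxolan-4-yl]-2,5-dihydrofuran-2-yl]acetate | C[Si](C)(C)OC(=O)C(OCc1ccccc1)[C@@H]1C=C[C@H]([C@H]2COC(C)(C)O2)O1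
F4 | step 5 | 2-(benzyloxy)-2-[(2S,5R)-5-[(4R)-2,2-dimethyl-1,3-dioxolan-4-yl]-2,5-dihydrofuran-2-yl]acetic acid | OC(=O)C(OCc1ccccc1)[C@@H]1C=C[C@H]([C@H]2COC(C)(C)O2)O1
F5 | step 5 | 2-hydroxy-2-[(2S,5R)-5-[(4R)-2,2-dimethyl-1,3-dioxolan-4-yl]oxolan-2-yl]acetic acid | OC(=O)C(O)[C@@H]1CC[C@H]([C@H]2COC(C)(C)O2)O1
F6 | step 8 | 1-{(2S,5R)-5-[(4R)-2,2-dimethyl-1,3-dioxolan-4-yl]oxolan-2-yl}ethan-1-one | CC(=O)[C@@H]1CC[C@H]([C@H]2COC(C)(C)O2)O1
F7 | step 13 | (1S)-1-{(2S,5R)-5-[(1R)-2-hydroxy-1-(triethylsilyloxy)ethyl]oxolan-2-yl}ethyl (2E)-3-[3,4-bis(tert-butyldimethylsilyloxy)phenyl]prop-2-enoate | C[C@H](OC(=O)/C=C/c1ccc(O[Si](C)(C)C(C)(C)C)c(O[Si](C)(C)C(C)(C)C)c1)[C@@H]1CC[C@H]([C@H](O[Si](CC)(CC)CC)CO)O1
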